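At early times in green, E stands at its charge and L has a half-life of 0.53 h, but E is pairing into E2, and I reckon the run from the free [E] left after that pairing.

    L + E → E + D (k1 = 88 M⁻¹ min⁻¹)
    E + D ⇌ E.D (K2 = 110 M⁻¹, k2 = 140 M⁻¹ min⁻¹)
    J + E.D → E + G (k3 = 3.7 M⁻¹ min⁻¹)
    E + E ⇌ E2 (K4 = 2.3 × 10⁵ M⁻¹, k4 = 150 M⁻¹ min⁻¹)
    E + G ⇌ E.G, settled at all times (K5 = 7.8 M⁻¹)

in all of them: E 0.25 mM; time 25 h

| run | L | J | remark |
|---|---|---|---|
| red | 0.050 M (fed, over 5.0 h) | 0.0750 M | all else is in the flask from the start; the feed brings no volume worth counting |
| grey | 0.050 M (fed, over 30 min) | 0.0750 M | all else is in the flask from the start; the feed brings no volume worth counting |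
| violet | 0.050 M | 0.0750 M (in portions, 2, over 5.0 h) | first portion at the start, last at 5.0 h |
| amber | 0.050 M | 0.0750 M (fed, over 5.0 h) | all else is in the flask from the start; the feed brings no volume worth counting |
| green | 0.050 M | 0.0750 M | everything together at the start |

- the best flask by amount of G, in percent of the L charged; "all alike" if 1.5 percentage points covers them all (red / grey / violet / amber / green / all alike)
- amount of G at the end, in percent of the L charged, red
- amount of G at the end, in percent of the L charged, grey
- amount of G at the end, in percent of the L charged, violet
- amount of G at the end, in percent of the L charged, amber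
- amount of G at the end, in percent of the L charged, green

- G is meant together with its E.G
- two of one species on the left: rate k times its square, two consumed each time
- run time (red): 25 h

**The round.** I start with the round alone. If every E sat as E.D and J stayed as charged, the L charge would turn over in 12.0 h, less than the run.

**The dimer.** Now I add the pairing, which is strongly favoured: its constant times the starting [E] is 58. My carried quantity is the free level [E]f, the [E] at which [E] plus twice the dimer constant times [E] squared equals the catalyst charge. It comes to 0.0223 mM.

**Two clocks.** At this level L decays at 0.00196 min⁻¹, a lifetime of 8.50 h. E.D is drained by J as well as by reopening, so [E.D]/([E][D]) is 90.3 M⁻¹, and D goes to G at 5.58 × 10⁻⁴ min⁻¹, a lifetime of 29.9 h. That is longer than the lifetime of L, so D to G is the rate-limiting step, and D piles up. Two first-order steps in series give 41.5% of G at the end, with the clock started at [E]f.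

**Head start.** The fall to [E]f takes 2.27 h, and L present during that fall gains the equivalent of 3.77 h at the level. Green has this gain. I let it cancel against falling [J] and the E held in E.D, and I commit to 41.5% for green. Red loses the gain, and its L also enters 2.50 h late on average. At the closing rate of G, that costs 11 percentage points, which puts red at 30.4%. Violet and amber hold their L from the start but receive their J late, and I place them just under green. Grey feeds for 30 min, less than the fall, so I let it keep part of the gain and place it below them and above red.

**The forecast.** The forecast names green best at 42%, puts violet at 40.5%, amber at 40% and grey at 40%, and puts red at 36%, above my figure, holding that “slow L feeding (red) loses the most”.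

**The flasks.** Red gives 27.2%, grey 35.2%, violet 37.5%, amber 37.6% and green 39.4%, so green is best, and green stands 12 points over red against my 11 points. Green has done half of its first-step turnover up to the end by 2.22 h. For green with E cut to 1.5 × 10⁻⁴ M, [E]f becomes 0.0170 mM, and the two clocks give 30.4%; that flask gives 28.8%.

The numbers of this flask belong to no real substance.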